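Readings and results are calculated with made-up constants, and the scatter is random.

In a one-step world each mole of starting material that leaves stands as target, and the ledger has two columns. This flask may have more: the starting material and the second substrate both take up reagent, reversibly or not, and the reagent crosses over from a held gas. So I check the two columns first.

all flasks: starting material 10 mM; gas 0.44 mM (held)

| run | second substrate | remark | time |
|---|---|---|---|
| delta | 5 mM | run made earlier |  |
| gamma | 20 mM | run made earlier |  |
| Monday's | 10.0 mM |  | 12 h |
| Friday's | 10.0 mM |  | 6.0 h |

| run | time / h | starting material / % | target / % |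
|---|---|---|---|
| delta | 0.500 | 97.8 | 2.1 |
| delta | 1.33 | 92.2 | 7.7 |
| delta | 2.50 | 85.2 | 15.2 |
| delta | 4.00 | 76.1 | 24.1 |
| delta | 6.00 | 64.8 | 35.2 |
| delta | 8.00 | 56.0 | 44.4 |
| gamma | 0.500 | 98.0 | 1.8 |
| gamma | 1.00 | 95.1 | 4.2 |
| gamma | 1.50 | 93.4 | 6.9 |
| gamma | 2.50 | 87.7 | 12.7 |
| gamma | 4.00 | 79.4 | 20.1 |
| gamma | 8.00 | 60.0 | 39.8 |

(scatter of a reading: 0.3 percentage points)

- at the start none of reagent is dissolved
- the numbers in the tables scatter by 0.3 percentage points (one standard deviation)
- steps thought possible: starting material + reagent <-> target; second substrate + reagent <-> second product; gas <-> reagent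

- which of these there is most of at the end, counted by the starting material in it, Monday's (starting material / target)
- which of these there is most of at the end, counted by the starting material in it, Friday's (starting material / target)
- the largest of these amounts at the end, in percent of the starting material charged, Monday's
- the largest of these amounts at the end, in percent of the starting material charged, Friday's

Counted in percent of the charge, the last readings give:

delta, 8.00 h: 56.0 % + 44.4 % = 100.4 %
gamma, 8.00 h: 60.0 % + 39.8 % = 99.8 %

Each sum adds two readings that scatter by 0.3 percentage points each, so these books show no third entry, and target is the other column I need.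

None of the reagent is dissolved at the start, and delta's first 2.50 h fall at 0.0641 h⁻¹, slower than what follows. So I open the books at that reading:

k(delta) = ln(85.2 / 56.0) / (8.00 h − 2.50 h) = 0.0763 h⁻¹
k(gamma) = ln(87.7 / 60.0) / (8.00 h − 2.50 h) = 0.0690 h⁻¹

Delta falls faster. Both new flasks hold 10.0 mM of second substrate, twice delta's and half gamma's, so I take the mean. This is the quantity I carry, the fall constant, a pseudo-first-order constant read from 2.50 h on: k = 0.0727 h⁻¹. The readings show no end state yet: delta's last 4.00 h still give 0.0767 h⁻¹.

From the mean reading 86.5 % at 2.50 h:

Friday's, 6.0 h: c(starting material) = 67.0 %, target 33.0 %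
Monday's, 12 h: c(starting material) = 43.4 %, target 56.6 %

The forecast says target at 57 % for Monday's and starting material at 66 % for Friday's, where my own Friday figure is 67.0 %. It holds that the second substrate “seems to act as a reversible sink for reagent rather than a strong competitor”.

The flask gives target at 57.7 % for Monday's and starting material at 66.5 % for Friday's.

    starting material + reagent ⇌ target (K = 16400 M⁻¹, k = 249 M⁻¹ h⁻¹)
    second substrate + reagent ⇌ second product (K = 655 M⁻¹, k = 267 M⁻¹ h⁻¹)
    gas ⇌ reagent, rate k3*(csat - [reagent]) (kL = 5.72 h⁻¹)

With k = 0.0727 h⁻¹, my starting material stood at 43.4 % against 42.3 % on Monday's and 67.0 % against 66.5 % on Friday's. Now read Friday's flask at 25 h. The same constant gives 16.9 %, and the flask holds 19.4 %, more than reckoned, with 80.6 % as target, so the leader there is target. Friday's flask at 60.0 h still holds 12.3 % of starting material.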